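## Structural features

The target is one oxolane ring (O1, C2–C5) carrying the same 4-hydroxy-3,5-dimethoxyphenyl ring on C2 and on C5, and a hydroxymethyl arm on C3 (arm carbon C9) and on C4. All four ring carbons are stereocentres in an unbroken row. The two aryl groups are cis (C2/C5), the C4 arm is trans to the C5 aryl, the two arms are trans (C3/C4), and the C3 arm is cis to the C2 aryl. This is (2S,3S,4S,5R) in the numbering used here, and (2R,3S,4S,5S) if numbered from the other aryl carbon. Because of that single cis pair the molecule has no symmetry, although its two halves have the same constitution. The fragile points are the two ring C–O bonds, each benzylic and para to a phenolic oxygen (ionisation under acid, hydrogenolysis), the oxidisable free phenols, and, in any carbonyl precursor, the epimerisable C3 centre. The real difficulty is the C2/C3 cis pair: C3 cannot be trans to both neighbours, so it must be set kinetically and not by equilibration. The key step uses the fact that C9 can be the carbonyl carbon of a 2,6-diaryl-oxan-4-one. C5, C4 and C2 of the oxolane are then C2, C3 and C6 of a chair with all three substituents equatorial, and the missing C3–C4 bond is made by a 1,2-shift that pushes the carbonyl carbon out of the ring.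

## Logic of the disconnections

17 ⇒ 16. The three O–benzyl bonds (two phenolic, one on the C4 arm) are cut. The phenols must be masked through enolate chemistry, and the C4 arm oxygen must not be free in the key step, where it would capture the ketene as a cis-fused lactone with the wrong C3 configuration. One protecting group type means one final operation. The demand is that hydrogenolysis stops before the ring C–O bonds are attacked.

16 ⇒ 15. No skeletal bond is cut; the C9 alcohol is traced to a methyl ester, the form in which C9 leaves the six-membered ring. The demand is reduction without epimerisation at C3.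

15 ⇒ 13 (through 14). The C3–C4 bond of the oxolane is cut and C4 is reattached to C9, which turns the five-membered ring into a six-membered diazo ketone with C9 as the ring carbonyl. Four contiguous centres with one awkward cis pair become three equatorial substituents on a chair plus one kinetic protonation. The demands are migration with retention and ketonisation on the face away from the C2 aryl.

13 ⇒ 11. The C=N2 unit is removed to a ring CH2. The demand is functionalisation at the methylene α-carbon only. The methine α-carbon carries an arm whose oxygen is β to the ketone, so the activating group is put on a kinetic enolate at low temperature, not by formylation under equilibrating alkoxide.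

11 ⇒ 9 (through 10). The ring O–C6 bond is cut (retro oxa-Michael) and C3 is allowed to be epimeric. C6 and C3 are then under thermodynamic control and only the carbinol carbon must carry absolute configuration. A syn aldol closes first to 10, so an explicit equilibration to 11 is planned. The demand is ring closure without retro-aldol or dehydration, and epimerisation without loss of benzyl alcohol.

9 ⇒ 7 + 3. The aldol C4–C5 bond is cut. The same aldehyde is used a second time, which exploits the equal constitution of the two halves. This is the one reagent-controlled step. The demand is α′-enolisation of an enone and addition to the Re face of 3.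

7 ⇒ 4 + 3. The C=C bond is cut (aldol condensation at the methyl group of 4). Because 4 is a β-alkoxy ketone, hydroxide-mediated condensation is avoided. The demand is kinetic methyl enolisation, followed by a separate mild elimination.

3 ⇒ 1 + 2. The phenolic O–benzyl bond is cut; a routine alkylation.

## Other disconnections considered

Alternative 1: The cut removes C4–C5 and O1–C5 from a 4,5-dihydrofuran. Forward, the ylide from a chiral benzylsulfonium salt such as A3 (or its mirror image) adds to the alkylidene carbon of keto ester A2, and the enolate oxygen displaces the sulfide to give the 4,5-trans dihydrofuran A1.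
- In favour: it is convergent, the sulfide supplies absolute configuration, the trans C4/C5 pair follows from the addition–displacement mechanism, and both arms arrive at useful oxidation levels. Syn addition of hydrogen across C2=C3 would make the C2/C3 cis pair automatically. On that point A1 is the better plan, since the chosen route leaves this pair to a protonation.
- Against: the key step sets only two of four centres. The other two depend on hydrogen adding to a tetrasubstituted donor–acceptor alkene on the face syn to the C4 arm and anti to the C5 aryl. The adjacent C4 substituent argues for the opposite face unless the arm is freed to direct a catalyst such as [Ir(cod)(PCy3)(py)]PF6. Such alkenes are sluggish, the C5–O bond is allylic and benzylic under hydrogenation, and A2 can isomerise or deconjugate.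
- Comparison: both plans are ionic and both leave one relationship to facial selectivity. Step economy is poorer, about eleven to twelve operations against eight, because A2 and A3 each need separate preparation.

Alternative 2: The cut is C2–C3. Forward, photoredox decarboxylation of acid A5 (both epimers at the acid-bearing carbon), for example with 4CzIPN and Cs2CO3, gives an α-alkoxybenzyl radical that closes 5-exo-trig onto the alkenylboronate. Reduction and protonation of the α-boryl radical give A4, and C–B oxidation delivers the C3 arm.
- In favour: the radical centre is planar, so C2 need not be controlled beforehand. The chair-like transition-state model places the C4 and C5 substituents pseudo-equatorial, which gives C3/C4 trans and C3/C5 cis, and the preference of 1-substituted hexenyl radicals for the 1,5-cis product points toward the needed C2/C3 cis pair. The arm is unmasked by oxidation, so no epimerisable carbonyl ever sits on C3. On that point A4 is better than the chosen plan.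
- Against: the cis preference at the radical carbon is the weakest of these effects and is least reliable for a bulky, stabilised benzylic radical. The electron-rich radical can be oxidised to an oxocarbenium ion or dimerise. A5 needs an enantiopure anti stereodiad, an alkenylboronate and a hindered secondary benzylic ether.
- Comparison: the two plans are equal in leaving the C2/C3 pair to kinetic control. The chosen plan is clearly shorter, eight operations against about twelve.

Alternative 3: The cuts are O1–C2 and C2–C3. Forward, Me3SiOTf condenses homoallylic alcohol A7 with aldehyde 3 to an oxocarbenium ion that is captured by the γ-carbon of the allylsilane, giving vinyl oxolane A6. Oxidative cleavage (OsO4/NaIO4), NaBH4 and debenzylation would finish the synthesis.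
- In favour: two ring bonds and two stereocentres form in one step, and the second aryl group enters as the simple aldehyde 3. In convergence at the key step A6 is at least the equal of the chosen plan.
- Against: a Lewis acid acts on a carbinol carbon bearing an electron-rich aryl group, so ionisation at C5 and 2-oxonia-Cope exchange threaten the enantiopurity. The product's benzylic ethers can epimerise under the same acid. The C2/C3 cis outcome depends on allylsilane geometry and transition-state shape. The vinyl group costs two further operations and passes through an epimerisable aldehyde on C3.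
- Comparison: the chosen plan keeps all acid-sensitive benzylic ethers away from strong Lewis acids and is shorter, eight operations against about ten to eleven. It has no answer as direct as A6 to forming C2 and C3 together.

Key step: step 6

Assumption: the (+)-antipode of diisopinocampheylboron triflate (from (−)-α-pinene) is taken to direct the Z enolate of 7 to the Re face of aldehyde 3, the face that gives the (5R) carbinol centre; should the sense be the reverse, the (−)-reagent is used in the same way and nothing else changes.

## Route

Step 1
Reactants: 1 syringaldehyde (4-hydroxy-3,5-dimethoxybenzaldehyde); 2 benzyl bromide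
Product: 3 4-(benzyloxy)-3,5-dimethoxybenzaldehyde
Conditions: K2CO3, DMF, 60 °C
Reagents that add atoms: none
Why: Williamson ether synthesis on the phenoxide; the aldehyde has no enolisable position and is untouched.

Step 2
Reactants: 4 4-(benzyloxy)butan-2-one; 3 4-(benzyloxy)-3,5-dimethoxybenzaldehyde
Product: 7 (E)-5-(benzyloxy)-1-[4-(benzyloxy)-3,5-dimethoxyphenyl]pent-1-en-3-one, via lithium aldolate 5 (not isolated), via aldol mesylate 6 (not isolated)
Conditions: LiN(iPr)2, THF, −78 °C; then 3; then MsCl, Et3N, −78 → 0 °C
Reagents that add atoms: none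
Why: Directed aldol condensation: kinetic deprotonation takes the methyl group of 4, which avoids the methylene enolate and hydroxide-induced loss of benzyl alcohol from this β-alkoxy ketone; aldolate 5 is mesylated in the flask to 6, and Et3N effects E1cB elimination to the conjugated E enone.

Step 3
Reactants: 7 (E)-5-(benzyloxy)-1-[4-(benzyloxy)-3,5-dimethoxyphenyl]pent-1-en-3-one; 3 4-(benzyloxy)-3,5-dimethoxybenzaldehyde
Product: 9 (1E,4R,5R)-4-[(benzyloxy)methyl]-1,5-bis[4-(benzyloxy)-3,5-dimethoxyphenyl]-5-hydroxypent-1-en-3-one (syn aldol), via Z-enol diisopinocampheylborinate 8 (not isolated)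
Conditions: (+)-Ipc2BOTf, iPr2NEt, CH2Cl2, −78 °C; then 3, −78 → −20 °C; then H2O2, pH 7 buffer, MeOH, 0 °C
Reagents that add atoms: none
Why: Reagent-controlled boron aldol: the triflate and amine enolise the only enolisable position of the enone to the Z-enol borinate 8, which adds to 3 through a closed chair transition state to give the syn aldol. The isopinocampheyl ligands select the Re face of the aldehyde and so set the (5R) carbinol centre, the one centre that carries absolute configuration through the route; the (4R) centre is corrected in step 4.

Step 4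
Reactants: 9 (1E,4R,5R)-4-[(benzyloxy)methyl]-1,5-bis[4-(benzyloxy)-3,5-dimethoxyphenyl]-5-hydroxypent-1-en-3-one
Product: 11 (2R,3S,6S)-3-[(benzyloxy)methyl]-2,6-bis[4-(benzyloxy)-3,5-dimethoxyphenyl]oxan-4-one (all three substituents equatorial), via 2,3-cis pyranone 10 (not isolated)
Conditions: [Pd(MeCN)4](BF4)2 (10 mol%), CH2Cl2, rt; then DBU (0.3 equiv), rt
Reagents that add atoms: none
Why: Lewis-acid activation of the enone by divalent palladium triggers a 6-endo-trig oxa-Michael addition through a chair with both aryl groups equatorial, which sets C6 cis to C2 and gives 10 with the arm axial, without retro-aldol or dehydration. Catalytic DBU then epimerises the enolisable C3 centre to the thermodynamically preferred all-equatorial 11; any residual 10 is separated and resubmitted.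

Step 5
Reactants: 11 (2R,3S,6S)-3-[(benzyloxy)methyl]-2,6-bis[4-(benzyloxy)-3,5-dimethoxyphenyl]oxan-4-one
Product: 13 (2R,3S,6R)-3-[(benzyloxy)methyl]-2,6-bis[4-(benzyloxy)-3,5-dimethoxyphenyl]-5-diazooxan-4-one, via trifluoroacetyl ketone 12 (not isolated)
Conditions: LiN(SiMe3)2, THF, −78 °C; CF3CO2CH2CF3; dilute aq HCl quench; then 4-AcNHC6H4SO2N3, Et3N, H2O, MeCN, rt
Reagents that add atoms: 4-acetamidobenzenesulfonyl azide, CC(=O)Nc1ccc(cc1)S(=O)(=O)N=[N+]=[N-]
Why: Detrifluoroacetylative diazo transfer: kinetic enolisation at −78 °C takes the C5 methylene, not the C3 methine, so the β-benzyloxy arm is not exposed to E1cB loss; C-trifluoroacetylation gives 12, and the sulfonyl azide transfers N2 with loss of the trifluoroacetyl group. C2, C3 and C6 are untouched.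

Step 6
Reactants: 13 (2R,3S,6R)-3-[(benzyloxy)methyl]-2,6-bis[4-(benzyloxy)-3,5-dimethoxyphenyl]-5-diazooxan-4-one
Product: 15 methyl (2S,3R,4S,5R)-4-[(benzyloxy)methyl]-2,5-bis[4-(benzyloxy)-3,5-dimethoxyphenyl]oxolane-3-carboxylate, via ketene 14 (not isolated)
Conditions: hν (365 nm), MeOH–THF (3:1), 0 °C
Reagents that add atoms: methanol, CO
Why: Excitation of the diazo ketone, held s-cis by the ring, expels N2 while the CH(CH2OBn) ring carbon shifts from the carbonyl carbon to the diazo carbon, giving ketene 14. This is the photochemical Wolff rearrangement, the standard ring contraction of cyclic 2-diazo ketones. The oxolane arises by contraction of the six-membered ring through that 1,2-shift (new C3–C4 bond), so no exo or endo cyclisation mode is involved. The migrating carbon keeps its configuration and the two aryl-bearing carbons are not touched, so C2, C4 and C5 of the oxolane inherit the 2,6-cis, 2,3-trans arrangement of 13. Methanol adds to the ketene to give the ester enol, and its ketonisation creates C3: the proton should arrive on the face of the exocyclic enol away from the adjacent C2 aryl group, the larger of the two flanking groups, which places the ester cis to that aryl; this is the usual kinetic result when an exocyclic enol next to an aryl-bearing carbon is protonated from its less hindered face. The step needs migration to beat 1,2-hydride shift from C6–H and O–H insertion, which the concerted s-cis pathway favours, and it needs facial selectivity at C3, which rests on the size difference between aryl and CH2OBn. The benzyl ether on the C4 arm prevents intramolecular capture of the ketene, and neutral, cold conditions keep the kinetically formed ester from epimerising.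

Step 7
Reactants: 15 methyl (2S,3R,4S,5R)-4-[(benzyloxy)methyl]-2,5-bis[4-(benzyloxy)-3,5-dimethoxyphenyl]oxolane-3-carboxylate
Product: 16 {(2S,3S,4S,5R)-4-[(benzyloxy)methyl]-2,5-bis[4-(benzyloxy)-3,5-dimethoxyphenyl]oxolan-3-yl}methanol
Conditions: LiAlH4, THF, 0 °C
Reagents that add atoms: none
Why: Hydride reduction of the ester to the primary alcohol; at 0 °C carbonyl addition is much faster than enolisation, so the C3 configuration is kept, and benzyl ethers and the oxolane are inert.

Step 8
Reactants: 16 {(2S,3S,4S,5R)-4-[(benzyloxy)methyl]-2,5-bis[4-(benzyloxy)-3,5-dimethoxyphenyl]oxolan-3-yl}methanol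
Product: 17 4,4′-[(2S,3S,4S,5R)-3,4-bis(hydroxymethyl)oxolane-2,5-diyl]bis(2,6-dimethoxyphenol), the target
Conditions: H2 (1 atm), 10% Pd/C, EtOAc–MeOH, rt
Reagents that add atoms: none
Why: Catalytic hydrogenolysis removes the two aryl benzyl ethers and the alkyl benzyl ether in one operation; under neutral conditions at 1 atm the hindered secondary ring C–O bonds should react more slowly, and no stereocentre is touched.

## Compound list

1 | syringaldehyde | COc1cc(C=O)cc(OC)c1O | starting material
2 | benzyl bromide | BrCc1ccccc1 | starting material
3 | 4-(benzyloxy)-3,5-dimethoxybenzaldehyde | COc1cc(C=O)cc(OC)c1OCc1ccccc1 | intermediate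
4 | 4-(benzyloxy)butan-2-one | CC(=O)CCOCc1ccccc1 | starting material
5 | lithium 5-(benzyloxy)-1-[4-(benzyloxy)-3,5-dimethoxyphenyl]-3-oxopentan-1-olate (racemic) | [Li+].[O-]C(CC(=O)CCOCc1ccccc1)c1cc(OC)c(OCc2ccccc2)c(OC)c1 | intermediate
6 | 5-(benzyloxy)-1-[4-(benzyloxy)-3,5-dimethoxyphenyl]-3-oxopentyl methanesulfonate (racemic) | CS(=O)(=O)OC(CC(=O)CCOCc1ccccc1)c1cc(OC)c(OCc2ccccc2)c(OC)c1 | intermediate
7 | (E)-5-(benzyloxy)-1-[4-(benzyloxy)-3,5-dimethoxyphenyl]pent-1-en-3-one | COc1cc(/C=C/C(=O)CCOCc2ccccc2)cc(OC)c1OCc1ccccc1 | intermediate
8 | (1E,3Z)-5-(benzyloxy)-1-[4-(benzyloxy)-3,5-dimethoxyphenyl]penta-1,3-dien-3-yl bis[(1S,2R,3S,5S)-2,6,6-trimethylbicyclo[3.1.1]heptan-3-yl]borinate | COc1cc(/C=C/C(OB([C@H]2C[C@H]3C[C@@H]([C@@H]2C)C3(C)C)[C@H]2C[C@H]3C[C@@H]([C@@H]2C)C3(C)C)=C/COCc2ccccc2)cc(OC)c1OCc1ccccc1 | intermediate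
9 | (1E,4R,5R)-4-[(benzyloxy)methyl]-1,5-bis[4-(benzyloxy)-3,5-dimethoxyphenyl]-5-hydroxypent-1-en-3-one | COc1cc(/C=C/C(=O)[C@H](COCc2ccccc2)[C@@H](O)c2cc(OC)c(OCc3ccccc3)c(OC)c2)cc(OC)c1OCc1ccccc1 | intermediate
10 | (2R,3R,6S)-3-[(benzyloxy)methyl]-2,6-bis[4-(benzyloxy)-3,5-dimethoxyphenyl]oxan-4-one (aryls cis, arm axial) | COc1cc([C@H]2O[C@@H](c3cc(OC)c(OCc4ccccc4)c(OC)c3)[C@@H](COCc3ccccc3)C(=O)C2)cc(OC)c1OCc1ccccc1 | intermediate
11 | (2R,3S,6S)-3-[(benzyloxy)methyl]-2,6-bis[4-(benzyloxy)-3,5-dimethoxyphenyl]oxan-4-one (all equatorial) | COc1cc([C@H]2O[C@@H](c3cc(OC)c(OCc4ccccc4)c(OC)c3)[C@H](COCc3ccccc3)C(=O)C2)cc(OC)c1OCc1ccccc1 | intermediate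
12 | 5-(trifluoroacetyl) derivative of 11, drawn as its ring enol, ring stereocentres as in 11 | COc1cc([C@H]2O[C@@H](c3cc(OC)c(OCc4ccccc4)c(OC)c3)[C@H](COCc3ccccc3)C(O)=C2C(=O)C(F)(F)F)cc(OC)c1OCc1ccccc1 | intermediate
13 | (2R,3S,6R)-3-[(benzyloxy)methyl]-2,6-bis[4-(benzyloxy)-3,5-dimethoxyphenyl]-5-diazooxan-4-one | COc1cc([C@H]2O[C@@H](c3cc(OC)c(OCc4ccccc4)c(OC)c3)[C@H](COCc3ccccc3)C(=O)C2=[N+]=[N-])cc(OC)c1OCc1ccccc1 | intermediate
14 | {4-[(benzyloxy)methyl]-2,5-bis[4-(benzyloxy)-3,5-dimethoxyphenyl]oxolan-3-ylidene}methanone (ketene; aryls cis, arm trans to the neighbouring aryl, as in 15) | COc1cc([C@H]2O[C@@H](c3cc(OC)c(OCc4ccccc4)c(OC)c3)[C@H](COCc3ccccc3)C2=C=O)cc(OC)c1OCc1ccccc1 | intermediate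
15 | methyl (2S,3R,4S,5R)-4-[(benzyloxy)methyl]-2,5-bis[4-(benzyloxy)-3,5-dimethoxyphenyl]oxolane-3-carboxylate | COc1cc([C@H]2O[C@@H](c3cc(OC)c(OCc4ccccc4)c(OC)c3)[C@H](COCc3ccccc3)[C@H]2C(=O)OC)cc(OC)c1OCc1ccccc1 | intermediate
16 | {(2S,3S,4S,5R)-4-[(benzyloxy)methyl]-2,5-bis[4-(benzyloxy)-3,5-dimethoxyphenyl]oxolan-3-yl}methanol | COc1cc([C@H]2O[C@@H](c3cc(OC)c(OCc4ccccc4)c(OC)c3)[C@H](COCc3ccccc3)[C@H]2CO)cc(OC)c1OCc1ccccc1 | intermediate
17 | 4,4′-[(2S,3S,4S,5R)-3,4-bis(hydroxymethyl)oxolane-2,5-diyl]bis(2,6-dimethoxyphenol) | COc1cc([C@H]2O[C@@H](c3cc(OC)c(O)c(OC)c3)[C@H](CO)[C@H]2CO)cc(OC)c1O | target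

## Step count and least certain steps

Total step count: 8. Longest linear sequence: 8 steps (1 → 3 → 7 → 9 → 11 → 13 → 15 → 16 → 17; ketone 4 enters at step 2 and aldehyde 3 is used again at step 3).

Step 6 (key step). The most likely failure is poor facial selectivity in the ketonisation that creates C3, because one face of the enol is flanked by the C2 aryl and the other by the C4 benzyloxymethyl arm, so the bias is only a difference in size. A secondary risk is 1,2-hydride shift from C6–H if nitrogen loss is not concerted. Fallback: the route is left at 15, obtained as a mixture with the C3-epimeric ester F1. The mixture is deprotonated with LiN(iPr)2 in THF at −78 °C to the lithium ester enolate F2, which is quenched at −78 °C with a hindered proton donor such as 2,6-di-tert-butylphenol. A bulky acid should amplify protonation on the face away from the aryl group. The route is rejoined at 15.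

Step 3. The most likely failures are insufficient enantioface selectivity, or sluggish enolisation of a ketone whose enolising carbon carries a CH2OBn group, by a very bulky boron triflate. Fallback: from 7, TMSOTf and Et3N give the silyl dienol ether F3. A Mukaiyama aldol with 3, catalysed by the acyloxyborane formed from BH3·THF and a 2-O-(2,6-diisopropoxybenzoyl)tartaric acid (enantiomer chosen for Re-face addition) in EtCN at −78 °C, should give the silyl-protected syn aldol F4. Dilute acid removes the silyl group and the route is rejoined at 9.

Step 4. The most likely failure is loss of benzyl alcohol by E1cB elimination from the C3 enolate during base-mediated epimerisation, since the arm oxygen is β to the ketone; ring opening followed by retro-aldol cleavage is a second possibility. Fallback: from 9, TsOH·H2O (catalytic) in toluene at 40 °C closes the ring and equilibrates C3 through the neutral enol and through reversible opening of the O1–C2 bond under control of C6. No enolate is formed, so E1cB loss is avoided. This detour makes no new compound (F0) and rejoins the route at 11.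

Step 5. The most likely failures are enolisation toward C3 instead of C5, followed by loss of the benzyloxy group, or incomplete C-acylation of a hindered enolate. Fallback: from 11, tert-butoxybis(dimethylamino)methane in toluene at 80 °C condenses at the only α-methylene to give the enaminone F5. Diazo transfer to the enaminone with 4-acetamidobenzenesulfonyl azide in MeCN at rt rejoins the route at 13.

Step 8. The most likely failure is hydrogenolysis of a ring C–O bond (C2–O1 or C5–O1) while the slowest benzyl ether, the one on the aliphatic arm, is still being cleaved. Fallback: from 16, non-reductive debenzylation with BCl3 and pentamethylbenzene as cation scavenger in CH2Cl2 at −78 °C gives 17 directly. This detour makes no new compound (F0) and rejoins the route at 17.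

## Further compounds

F1 | step 6 | methyl (2S,3S,4S,5R)-4-[(benzyloxy)methyl]-2,5-bis[4-(benzyloxy)-3,5-dimethoxyphenyl]oxolane-3-carboxylate (C3 epimer of 15) | COc1cc([C@H]2O[C@@H](c3cc(OC)c(OCc4ccccc4)c(OC)c3)[C@H](COCc3ccccc3)[C@@H]2C(=O)OC)cc(OC)c1OCc1ccccc1
F2 | step 6 | lithium enolate of ester 15 | COc1cc([C@H]2O[C@@H](c3cc(OC)c(OCc4ccccc4)c(OC)c3)[C@H](COCc3ccccc3)C2=C([O-])OC)cc(OC)c1OCc1ccccc1.[Li+]
F3 | step 3 | {[(1E,3Z)-5-(benzyloxy)-1-[4-(benzyloxy)-3,5-dimethoxyphenyl]penta-1,3-dien-3-yl]oxy}trimethylsilane | COc1cc(/C=C/C(O[Si](C)(C)C)=C/COCc2ccccc2)cc(OC)c1OCc1ccccc1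
F4 | step 3 | (1E,4R,5R)-4-[(benzyloxy)methyl]-1,5-bis[4-(benzyloxy)-3,5-dimethoxyphenyl]-5-[(trimethylsilyl)oxy]pent-1-en-3-one | COc1cc(/C=C/C(=O)[C@H](COCc2ccccc2)[C@@H](O[Si](C)(C)C)c2cc(OC)c(OCc3ccccc3)c(OC)c2)cc(OC)c1OCc1ccccc1
F0 | step 4 | none | none
F5 | step 5 | 5-[(dimethylamino)methylidene] derivative of 11, ring stereocentres as in 11 | COc1cc([C@H]2O[C@@H](c3cc(OC)c(OCc4ccccc4)c(OC)c3)[C@H](COCc3ccccc3)C(=O)C2=CN(C)C)cc(OC)c1OCc1ccccc1
F0 | step 8 | none | none
A1 | alternative 1 | methyl 4,5-trans-2,5-bis[4-(benzyloxy)-3,5-dimethoxyphenyl]-4-{[(tert-butyldimethylsilyl)oxy]methyl}-4,5-dihydrofuran-3-carboxylate | COc1cc(C2=C(C(=O)OC)[C@@H](CO[Si](C)(C)C(C)(C)C)[C@H](c3cc(OC)c(OCc4ccccc4)c(OC)c3)O2)cc(OC)c1OCc1ccccc1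
A2 | alternative 1 | methyl 2-[4-(benzyloxy)-3,5-dimethoxybenzoyl]-4-[(tert-butyldimethylsilyl)oxy]but-2-enoate | COC(=O)C(=CCO[Si](C)(C)C(C)(C)C)C(=O)c1cc(OC)c(OCc2ccccc2)c(OC)c1
A3 | alternative 1 | (2R,5R)-1-[4-(benzyloxy)-3,5-dimethoxybenzyl]-2,5-dimethylthiolan-1-ium trifluoromethanesulfonate | C[C@@H]1CC[C@@H](C)[S+]1Cc1cc(OC)c(OCc2ccccc2)c(OC)c1.[O-]S(=O)(=O)C(F)(F)F
A4 | alternative 2 | 2,5-cis-diaryl-4-(benzyloxymethyl)-3-(pinacolborylmethyl)oxolane with the target configuration | COc1cc([C@H]2O[C@@H](c3cc(OC)c(OCc4ccccc4)c(OC)c3)[C@H](COCc3ccccc3)[C@H]2CB2OC(C)(C)C(C)(C)O2)cc(OC)c1OCc1ccccc1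
A5 | alternative 2 | 2-[4-(benzyloxy)-3,5-dimethoxyphenyl]-2-{[(1R,2S,3E)-2-[(benzyloxy)methyl]-1-[4-(benzyloxy)-3,5-dimethoxyphenyl]-4-(4,4,5,5-tetramethyl-1,3,2-dioxaborolan-2-yl)but-3-en-1-yl]oxy}acetic acid (both epimers at C2 of the acid) | OC(=O)C(c1cc(OC)c(OCc2ccccc2)c(OC)c1)O[C@@H](c1cc(OC)c(OCc2ccccc2)c(OC)c1)[C@H](COCc1ccccc1)/C=C/B1OC(C)(C)C(C)(C)O1
A6 | alternative 3 | 2,5-cis-diaryl-4-(benzyloxymethyl)-3-vinyloxolane with the target configuration | COc1cc([C@H]2O[C@@H](c3cc(OC)c(OCc4ccccc4)c(OC)c3)[C@H](COCc3ccccc3)[C@H]2C=C)cc(OC)c1OCc1ccccc1
A7 | alternative 3 | (1R,2S,3E)-2-[(benzyloxy)methyl]-1-[4-(benzyloxy)-3,5-dimethoxyphenyl]-5-(trimethylsilyl)pent-3-en-1-ol | O[C@@H](c1cc(OC)c(OCc2ccccc2)c(OC)c1)[C@H](COCc1ccccc1)/C=C/C[Si](C)(C)C
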